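Ring C is disconnected at C4–C4a and O1–C2, so that C4, C3 (with the C9 anisylmethyl arm) and C2 derive from 2-(4-methoxybenzyl)acrylic acid and ring A from unprotected 2,6-dihydroxy-4-methoxy-3-methylbenzaldehyde. The key step exploits the single unsubstituted carbon of ring A (future C4a), which lies between the methoxy-bearing C5 and the hydroxyl-bearing C8a and is meta to the formyl group. In one acid-mediated operation this carbon is acylated and the adjacent hydroxyl adds to the acrylic CH2, closing ring C as a 3-benzylchroman-4-one that already carries 5-OMe, 6-Me, 7-OH and 8-CHO. Dehydrogenation of C2–C3 then gives the chromone.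

Key step: step 6

Remarks on the chemistry:
- Chromone numbering (O1, C2, C3, C4, C4a, C5 to C8, C8a; C9 is the benzylic CH2) is used for the bicyclic compounds, benzaldehyde numbering for the ring A precursors.
- The target has no stereocentre. C3 of chromanone 13 is formed racemic and becomes sp2 in step 7.
- The aldehyde is carried unprotected: it is chelated by its two ortho hydroxyls, and an acetal would not survive the acid of step 6.

Step 1
Reactants: 1 diethyl malonate; 2 4-methoxybenzyl chloride
Product: 3 diethyl 2-(4-methoxybenzyl)malonate
Conditions: NaH (1.0 equiv), 1 (1.5 equiv), THF, 0 °C to rt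
Reagents that add atoms: none
Why: Malonic ester alkylation, an SN2 displacement of the reactive benzylic chloride by the malonate carbanion, with excess 1 and an aprotic solvent holding back dialkylation and solvolysis of 2.

Step 2
Reactants: 3 diethyl 2-(4-methoxybenzyl)malonate
Product: 4 2-(4-methoxybenzyl)malonic acid
Conditions: KOH (3 equiv), EtOH/H2O, reflux; then HCl (aq), 0 °C
Reagents that add atoms: potassium hydroxide, [K+].[OH-]
Why: Ester saponification by acyl–oxygen cleavage should be clean on an unhindered malonate, and cold acidification frees the diacid without decarboxylation.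

Step 3
Reactants: 4 2-(4-methoxybenzyl)malonic acid
Product: 6 2-(4-methoxybenzyl)acrylic acid, via Mannich base 5 (not isolated)
Conditions: (CH2O)n (2 equiv), Et2NH (1.1 equiv), EtOAc, reflux; HCl (aq) work-up
Reagents that add atoms: formaldehyde (from paraformaldehyde), C=O
Why: Mannich reaction of the malonic acid with (diethylamino)methanol, formed in the flask from formaldehyde and Et2NH, gives 5, which on heating loses CO2 and Et2NH in a decarboxylative elimination, the standard way to 2-benzylacrylic acids.

Step 4
Reactants: 7 2,4,6-trihydroxytoluene
Product: 9 2,4,6-trihydroxy-3-methylbenzaldehyde, via iminium chloride 8 (not isolated)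
Conditions: POCl3 (1.1 equiv), DMF (1.2 equiv), EtOAc, 0 °C to rt; then H2O, 60 °C
Reagents that add atoms: N,N-dimethylformamide, CN(C)C=O; water, O
Why: Vilsmeier–Haack formylation, in which the chloroiminium reagent from DMF and POCl3 attacks one of the two equivalent free carbons of the symmetric phloroglucinol, the deactivated iminium salt 8 resists a second formylation, and water hydrolyses it to the aldehyde.

Step 5
Reactants: 9 2,4,6-trihydroxy-3-methylbenzaldehyde
Product: 10 2,6-dihydroxy-4-methoxy-3-methylbenzaldehyde
Conditions: Me2SO4 (1.0 equiv), K2CO3 (1.0 equiv), acetone, 0 °C to rt, N2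
Reagents that add atoms: dimethyl sulfate, COS(=O)(=O)OC
Why: Williamson O-methylation directed by acidity: the C4 hydroxyl para to the formyl group is a vinylogous acid and the only one that cannot chelate the carbonyl, so one equivalent of weak base and a hard methylating agent should etherify it in preference to the two ortho hydroxyls.

Step 6
Reactants: 10 2,6-dihydroxy-4-methoxy-3-methylbenzaldehyde; 6 2-(4-methoxybenzyl)acrylic acid
Product: 13 racemic 7-hydroxy-5-methoxy-3-(4-methoxybenzyl)-6-methyl-4-oxochromane-8-carbaldehyde, via acyl mesylate 11 (not isolated), via aryl vinyl ketone 12 (not isolated)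
Conditions: 6 (1.3 equiv), P2O5/MeSO3H (1:10 w/w), 60 °C; then ice/H2O
Reagents that add atoms: none
Why: In P2O5/MeSO3H acid 6 is converted into mixed anhydride 11, which transfers its acyl group to C5 of 10 (directly or by O-acylation and Fries shift); C5 is the only unsubstituted ring carbon, is activated by an ortho hydroxyl, an ortho methoxy and a para hydroxyl and lies meta to the formyl group, and the result is aryl vinyl ketone 12 with the new C4–C4a bond. The C6 hydroxyl of 12, the only one ortho to the new ketone, then adds to the CH2 terminus of the protonated enone in a 6-endo-trig oxa-Michael closure that forms O1–C2 and ring C. The closest known reaction type is the one-pot Friedel–Crafts acylation and oxa-Michael annulation of phloroglucinol-type phenols with α,β-unsaturated acids to chroman-4-ones in P2O5/MeSO3H, polyphosphoric acid or BF3·OEt2. C3 arises by unselective protonation of the enol left by the conjugate addition, so 13 should be racemic, which is immaterial because C3 becomes sp2 in step 7. The step needs chemoselectivity for C-acylation of ring A over acylation of the anisyl ring (whose carbons next to the tether are meta to its methoxy group) and over conjugate C-alkylation that would lead to a dihydrocoumarin, which the dehydrating acylating medium and the threefold activation of C5 should secure; the regiochemistry of both new bonds is fixed because ring A offers one free carbon and one hydroxyl beside it.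

Step 7
Reactants: 13 racemic 7-hydroxy-5-methoxy-3-(4-methoxybenzyl)-6-methyl-4-oxochromane-8-carbaldehyde
Product: 15 7-hydroxy-5-methoxy-3-(4-methoxybenzyl)-6-methyl-4-oxo-4H-chromene-8-carbaldehyde, via 3-iodochromanone 14 (not isolated)
Conditions: I2 (0.2 equiv), DMSO, 120 °C
Reagents that add atoms: none
Why: Iodine-catalysed dehydrogenation of a chroman-4-one in DMSO, in which the ketone enolises toward C3 (its only enolisable α-carbon), is iodinated to 14 and loses HI to place the double bond at C2–C3 while DMSO reoxidises HI to I2; the fully substituted phenol ring, the chelated aldehyde and the p-methoxybenzylic CH2 should be left alone, which is why this oxidant is preferred to quinones or hypervalent iodine reagents.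

Compound list
1 | diethyl malonate | CCOC(=O)CC(=O)OCC | starting material
2 | 4-methoxybenzyl chloride | COc1ccc(CCl)cc1 | starting material
3 | diethyl 2-(4-methoxybenzyl)malonate | CCOC(=O)C(Cc1ccc(OC)cc1)C(=O)OCC | intermediate
4 | 2-(4-methoxybenzyl)malonic acid | COc1ccc(CC(C(=O)O)C(=O)O)cc1 | intermediate
5 | 2-[(diethylamino)methyl]-2-(4-methoxybenzyl)malonic acid (Mannich base, not isolated) | CCN(CC)CC(Cc1ccc(OC)cc1)(C(=O)O)C(=O)O | intermediate
6 | 2-(4-methoxybenzyl)acrylic acid | C=C(Cc1ccc(OC)cc1)C(=O)O | intermediate
7 | 2,4,6-trihydroxytoluene | Cc1c(O)cc(O)cc1O | starting material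
8 | N-methyl-N-[(2,4,6-trihydroxy-3-methylphenyl)methylidene]methanaminium chloride (iminium chloride, not isolated) | C[N+](C)=Cc1c(O)cc(O)c(C)c1O.[Cl-] | intermediate
9 | 2,4,6-trihydroxy-3-methylbenzaldehyde | O=Cc1c(O)cc(O)c(C)c1O | intermediate
10 | 2,6-dihydroxy-4-methoxy-3-methylbenzaldehyde | O=Cc1c(O)c(C)c(OC)cc1O | intermediate
11 | 2-(4-methoxybenzyl)acrylic methanesulfonic anhydride (acyl mesylate, not isolated) | C=C(Cc1ccc(OC)cc1)C(=O)OS(C)(=O)=O | intermediate
12 | 2,6-dihydroxy-4-methoxy-5-[2-(4-methoxybenzyl)acryloyl]-3-methylbenzaldehyde (aryl vinyl ketone, not isolated) | C=C(Cc1ccc(OC)cc1)C(=O)c1c(O)c(C=O)c(O)c(C)c1OC | intermediate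
13 | racemic 7-hydroxy-5-methoxy-3-(4-methoxybenzyl)-6-methyl-4-oxochromane-8-carbaldehyde | COc1ccc(CC2COc3c(C=O)c(O)c(C)c(OC)c3C2=O)cc1 | intermediate
14 | racemic 7-hydroxy-3-iodo-5-methoxy-3-(4-methoxybenzyl)-6-methyl-4-oxochromane-8-carbaldehyde (3-iodochromanone, not isolated) | COc1ccc(CC2(I)COc3c(C=O)c(O)c(C)c(OC)c3C2=O)cc1 | intermediate
15 | 7-hydroxy-5-methoxy-3-(4-methoxybenzyl)-6-methyl-4-oxo-4H-chromene-8-carbaldehyde (achiral) | COc1ccc(Cc2coc3c(C=O)c(O)c(C)c(OC)c3c2=O)cc1 | target

Total step count: 7.
Longest linear sequence: 5 steps (steps 1, 2, 3, 6, 7); the aldehyde branch (steps 4, 5) joins at step 6.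

Steps most likely to fail

1. Step 6. The acyl donor may be diverted before the formyl-deactivated ring is C-acylated: by conjugate C-alkylation of ring A with lactonisation, by cyclisation onto its own anisyl ring, or by oligomerisation. The chelated hydroxy aldehyde may also condense with electron-rich arenes in the hot acid. The fallback sets out from 10 and returns at 13, and it separates the acylation from the introduction of C2. Compound 10 would be acylated at C5 with commercial 3-(4-methoxyphenyl)propanoic acid (COc1ccc(CCC(=O)O)cc1) in BF3·OEt2 at 80 °C. This saturated acid can neither polymerise nor add in a conjugate sense, and it should give the dihydrochalcone 2,6-dihydroxy-4-methoxy-5-[3-(4-methoxyphenyl)propanoyl]-3-methylbenzaldehyde F1. Heating F1 with paraformaldehyde and Et2NH in MeOH, the established ring closure to homoisoflavanones, should give the Mannich base 5-{2-[(diethylamino)methyl]-3-(4-methoxyphenyl)propanoyl}-2,6-dihydroxy-4-methoxy-3-methylbenzaldehyde F2. F2 eliminates diethylamine to enone 12, which closes to 13.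

2. Step 5. Site control in the alkylation may be lost through methylation of an ortho hydroxyl, double methylation, or C-methylation of the phloroglucinol anion. The fallback sets out from 9 and returns at 10, and it moves the selectivity from ether formation to ether cleavage. Compound 9 would be exhaustively O-methylated (excess Me2SO4, K2CO3, acetone, reflux) to 2,4,6-trimethoxy-3-methylbenzaldehyde F3. The two ethers flanking the formyl group would then be cleaved by chelation-directed demethylation with AlCl3 in chlorobenzene at 80 °C. The carbonyl-bound Lewis acid reaches only the ortho methoxy groups and should spare the remote para ether, giving 10.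

3. Step 7. Conversion of the hindered, electron-poor ketone may stall, or the hot oxidising medium may act elsewhere (iodination of the anisyl ring, cleavage of the C5 methyl ether by HI, oxidation at C9). The fallback sets out from 13 and returns at 15, and it replaces the catalytic one-pot oxidation by a stoichiometric halogenation and a separate base-induced elimination at lower temperature. Bromination at C3 with PhNMe3Br3 in THF at 0 °C to rt should give racemic 3-bromo-7-hydroxy-5-methoxy-3-(4-methoxybenzyl)-6-methyl-4-oxochromane-8-carbaldehyde F4. Li2CO3/LiBr in DMF at 100 °C would then eliminate HBr from F4 to give 15.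

Further compounds
F1 | step 6 | 2,6-dihydroxy-4-methoxy-5-[3-(4-methoxyphenyl)propanoyl]-3-methylbenzaldehyde | COc1ccc(CCC(=O)c2c(O)c(C=O)c(O)c(C)c2OC)cc1
F2 | step 6 | racemic 5-{2-[(diethylamino)methyl]-3-(4-methoxyphenyl)propanoyl}-2,6-dihydroxy-4-methoxy-3-methylbenzaldehyde | CCN(CC)CC(Cc1ccc(OC)cc1)C(=O)c1c(O)c(C=O)c(O)c(C)c1OC
F3 | step 5 | 2,4,6-trimethoxy-3-methylbenzaldehyde | COc1cc(OC)c(C=O)c(OC)c1C
F4 | step 7 | racemic 3-bromo-7-hydroxy-5-methoxy-3-(4-methoxybenzyl)-6-methyl-4-oxochromane-8-carbaldehyde | COc1ccc(CC2(Br)COc3c(C=O)c(O)c(C)c(OC)c3C2=O)cc1
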